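(The runs are simulated with constants of no real substance, and the scatter is random.)

I decide to ask one thing of each flask: what chance does a molecule of intermediate, once formed, have of still being there at 8.0 h?

| setting | red | amber | gamma | beta | epsilon | eta | theta |
|---|---|---|---|---|---|---|---|
| substrate | 0.016 M | 0.073 M | 0.020 M | 0.030 M | 0.050 M | 0.080 M | 0.12 M |
| coupling partner | 1.05 equiv | 1.05 equiv | 1.05 equiv | 1.05 equiv | 1.05 equiv | 1.05 equiv | 1.05 equiv |
| second reagent | 1.5 equiv | 1.5 equiv | 1.50 equiv | 1.50 equiv | 1.50 equiv | 1.50 equiv | 1.50 equiv |
| remark | run made earlier | run made earlier |  |  |  |  |  |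
| time |  |  | 8.0 h | 8.0 h | 8.0 h | 8.0 h | 8.0 h |

- red (time / h: intermediate / %, target / %, substrate / %): 0.417: 1, 0, 89; 0.833: 8, 0, 79; 1.50: 7, 2, 67; 3.00: 12, 3, 51; 6.00: 12, 4, 31
- amber (time / h: intermediate / %, target / %, substrate / %): 0.417: 12, 0, 62; 0.833: 20, 2, 45; 1.50: 20, 6, 26; 3.00: 20, 8, 12; 6.00: 13, 14, 2

(scatter of a reading: 1.5 percentage points)

- "hardly changes" means that all values lie within two and a half points (for a concentration: within two and a half percent of the largest)

* [intermediate] at the end for gamma, beta, epsilon, eta, theta, in this order
* how that number moves from the first to the last of them (falls all the way / rises, then falls / rises all the way / hardly changes / falls, then rises)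

The bench rule is to read the plateau and multiply it by the loading. The amber run reads 20 % intermediate at 0.833 h and 20 % at 3.00 h, and the red run reads 12 % at 6.00 h, so on these two runs the percentage does not fall with loading, and multiplying it by a growing c(substrate) gives a rising row. That rule lasts while substrate feeds the plateau. The amber run shows the border: by 3.00 h substrate is down to 12 %, and by 6.00 h intermediate has dropped to 13 %.

Read as a pseudo-first-order decay, that drop gives a drain time of 6.96 h at the amber loading. This is a reading and carries the scatter. Every charge scales with the loading, so I assume the drain time shortens in inverse proportion. I call the time left after 3.00 h, divided by the drain time at a flask's loading, its drain number n, and in my estimate a molecule present at 3.00 h then has a chance of e to the minus n of surviving to the end. In this estimate, loading times survival peaks where n equals one, at a c(substrate) of 0.102 M. That lies above eta's charge and below theta's.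

My reckoning on the amber plateau gives eta n = 0.787 and 0.00728 M, and theta n = 1.18 and 0.00737 M. These two are level within the scatter, so I expect the row to turn at its top.

The forecast differs from this: it gives 0.0028 M, 0.0043 M, 0.0065 M, 0.0088 M, 0.0105 M, and writes that “the absolute concentration still rises throughout”, so its shape is rises all the way.

The flask gives 0.00244 M, 0.00384 M, 0.00585 M, 0.00709 M, 0.00685 M: rises, then falls.

    substrate + coupling partner → intermediate (k = 6.50 M⁻¹ h⁻¹)
    second reagent + intermediate → target (k = 2.90 M⁻¹ h⁻¹)
    substrate + second reagent → side product (k = 6.20 M⁻¹ h⁻¹)
    target ⇌ isomer of the product (K = 11.0, k = 0.170 h⁻¹)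
    coupling partner → decomposed reagent (k = 0.350 h⁻¹)
    substrate ⇌ dormant form (K = 0.870, k = 0.0590 h⁻¹)

Theta has a drain number of 1.18 and an estimated survival chance of 0.307, which my reckoning on the amber plateau turns into 6.15 % against the 5.71 % theta holds at the end. Part of what theta keeps comes from two things acting together, the falling second reagent and the length of the run: without that fall, theta ends at 8.01 × 10⁻⁴ M instead of 0.00685 M, and a run ten times as long leaves 1.86 × 10⁻⁸ M. Gamma, with a drain number of 0.197, has an estimated survival chance of 0.821 and ends at 12.2 %.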